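Compound numbers used throughout (full list after the steps): 1–5 ring D–E line, 6–8 squarate line, 9–12 vinyl addition, 13–15 key step, 16–18 ring A phenol, 19–22 ring B iodide, 23 A–B bromide, 24 permethyl ether, 25 target.

## Analysis of the target

The target is a linear phlorethol-type oligomer: five benzene rings, lettered A to E from the 2,4,6-trihydroxyphenyl end, joined only by four diaryl ether oxygens and carrying thirteen free phenolic hydroxyls. It has no stereocentre and no isolable axis, so the whole problem is constitutional: which oxygen of which ring bears which aryl group. Ring A is a phloroglucinol ether. Ring B is 1,3,4,5-tetraoxygenated (ether to A on C1, hydroxyls on C3 and C4, ether to C on C5). Ring D is 1,3,4,5-tetraoxygenated with its ether to E on C4 between two hydroxyls, and ring E is a pyrogallol 5-ether. The free polyphenol, with pyrogallol-like arrays in rings B, C and E, is oxidised readily by air, above all under base, so it should be unveiled only in the last step from a permethyl ether. The difficulty is that the rings differ only in oxygen placement, several ether oxygens are flanked on both sides, and a misplaced ether gives an isomer that is very hard to recognise. The strategy rests on ring C, numbered C1 (ether oxygen to ring B), C2 (the only hydrogen), C3, C4, C5 (hydroxyls) and C6 (ether oxygen to ring D). Its five contiguous oxygens and one hydrogen are what four oxygen-bearing squarate carbons plus a 1-oxygenated vinyl unit deliver. The vinyl CH2 becomes C2–H and the squarate carbonyl carbon becomes C1 with a free hydroxyl.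

## Retrosynthetic reasoning

**25 to 24.** All thirteen O–CH3 bonds are cut at once. Methyl ethers are chosen because they survive organolithium addition, thermolysis at about 135 °C and hot basic copper couplings, and they need a single deprotection. The forward step must cleave every methyl ether without touching the four diaryl ether bonds.

**24 to 15 and 23.** The bond between the ring C oxygen on C1 and C5 of ring B is cut. This splits the molecule three rings to two. The oxygen stays with ring C because the key step delivers exactly this oxygen as the only free hydroxyl of 15. The other ring C ether, to ring D, is flanked on both sides and would be the worst to make by coupling, so it is not touched here. The forward reaction is a copper-catalysed etherification of phenol 15 with aryl bromide 23.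

**15 to 12.** Ring C is taken apart at the C1–C2 bond (phenol carbon to CH) and refolded into cyclobutenone 12. In 12 the ring D ether sits on the carbon next to the carbonyl, two methoxy groups come from the squarate core, and the third comes from the methoxyvinyl group. This installs all five oxygens and the ring D ether by connectivity alone. The forward reaction must open the four-membered ring with the alkenyl group turned inward and then close the six-membered ring.

**12 to 8 and 9.** The C–C bond between C4 of the cyclobutenone and the vinyl carbon is cut, together with the O–CH3 bond on C4. Forward, the α-lithiated vinyl ether 10 (from 9) adds to one carbonyl of squarate 8 and alkoxide 11 is methylated in the same flask. The addition must occur at the carbonyl next to the methoxy-bearing carbon. That carbonyl is conjugated with the weaker aryloxy donor and has the smaller neighbour.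

**8 to 6 and 5.** The two C–O bonds on the squarate core are cut. Forward, the two chlorides of 6 are replaced one after the other, first by the one-carbon alcohol (via 7), then by phenol 5. Chloride is by far the best leaving group present, so the order of introduction should be kept.

**5 to 3 to 1 and 2.** The phenolic oxygen of 5 is traced to the formyl group of 3 (aldehyde to formate 4 to phenol). The ring D–O–ring E bond is cut on the ring E side. The hindered oxygen nucleophile of 1 is then paired with the unhindered boron partner 2. The para-formyl group keeps that phenol from oxidising during an oxidative copper coupling.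

**23 to 18 and 22, then to 16, 19 and 20.** The ring A–O–ring B bond is cut on the ring B side, where the carbon has hydrogen on both flanks; the ring A carbon sits between two methoxy groups. Ring B becomes bromo-iodide 22, whose unhindered C–I bond reacts before the methoxy-flanked C–Br bond kept for the union with 15. Iodide 22 comes from 19 and 20 by sterically directed C–H borylation (via 21) at the only position without an ortho substituent, then iodination. Phenol 18 comes from aldehyde 16 via formate 17.

## Alternatives that were turned down

**Alternative 1: three-component assembly on a ruthenium-bound ring C.** Both ether bonds of ring C are cut at once. Forward, the cyclopentadienyl complex of divalent ruthenium A2, [CpRu(η6-1,2-dichloro-3,4,5-trimethoxybenzene)]PF6, would react first with the phenoxide of the A–B phenol A3 and then with the phenoxide of 5. The product is A1, the [CpRu]PF6 complex of 24, and photolysis would release 24.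
- For: it is the most convergent plan, joining three fragments in one pot, and would very likely have a shorter longest linear sequence than the chosen route. Substitution on such cationic chloroarene complexes is mild and well known. On these points it is stronger.
- Against: the two chlorides of A2 differ only in their neighbour (H versus OMe). Which phenoxide ends up where rests on a kinetic preference, and a reversed order gives an isomer with the same mass and nearly the same spectra. The second substitution must occur at a carbon flanked by the new aryloxy group and a methoxy group on a ring with four donors. Ruthenium is stoichiometric, and the dichloroarene of A2 needs its own regiocontrolled synthesis.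
- In its place the chosen strategy fixes the ring D ether by the connectivity of 12 and leaves one hydroxyl, at a known position, for the last coupling.

**Alternative 2: ring A by double Claisen annulation.** Two C–C bonds of ring A are cut. Forward, the alkoxide-derived dienolate of diethyl 3-oxopentanedioate A6 would be C-acylated at both terminal carbons by the two ester groups of the aryloxymalonate A5, giving the phloroglucinol diester A4.
- For: the ring A ether oxygen is in place before the ring exists, so no coupling at a di-ortho-substituted, oxidation-prone ring A oxygen is needed. That coupling (step 8) is a weak point of the chosen route, and here the alternative is stronger. The reagents are commodity chemicals.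
- Against: the ring-forming event is spent on the simplest ring. A5 has an acidic C–H between two esters and an aryloxy group; under alkoxide it is largely enolised and then a poor acyl donor, while A6 can self-condense. After A4, ester hydrolysis, double decarboxylation, tri-O-methylation and debenzylation are still needed to reach A3, about four more operations, against three steps in all for 23. Ring C, with five oxygens and two different ethers, stays unsolved and falls to a hindered coupling.
- The chosen strategy uses its ring construction where the substitution pattern is hardest.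

**Alternative 3: formyl groups as activators, then triple Dakin oxidation.** Three hydroxyl C–O bonds on rings B, C and E are traced back to formyl groups, which first activate fluoroarenes for ether formation by nucleophilic aromatic substitution. Forward, the trialdehyde A8 with a peracid and then basic methanolysis would give the triol A7 in three Baeyer–Villiger-type events.
- For: the ether bonds are made without metal, with regiochemistry fixed by where the fluoride sits. The activators become required oxygens in one operation. No organolithium, labile squarate or thermolysis is involved, and A7 needs only the same final demethylation. In reliability of the individual bond-forming reactions it is as strong as or stronger than the chosen route, at comparable length.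
- Against: in A8 the ring C formyl group is para to the ether to ring B but meta to the ether to ring D, and ring D has no formyl group. The most crowded ether of the molecule therefore gains nothing from the tactic and needs different chemistry. Every electrophile carries two or three oxygen donors that slow substitution. Three aldehydes must survive successive basic couplings, and the final peracid step meets the very electron-rich ring A.
- The chosen strategy never has to form that crowded ring C–ring D ether by coupling onto a finished arene, because the oxygen is attached while ring C is still a squarate.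

Key step: step 5

Remark: the target has no stereogenic element; the only stereocentre in the route (C4 of 11 and 12) is racemic and is erased in step 5.

## Route

Step 1
Reactants: 1 syringaldehyde; 2 3,4,5-trimethoxyphenylboronic acid
Product: 3 3,5-dimethoxy-4-(3,4,5-trimethoxyphenoxy)benzaldehyde
Conditions: 2 (2 equiv), Cu(OAc)2 (1 equiv), pyridine (5 equiv), 4 Å MS, CH2Cl2, air, rt
Reagents that add atoms: none
Why: Chan–Lam–Evans O-arylation: the aryl group passes from boron to the phenoxide of divalent copper and C–O reductive elimination follows at room temperature from trivalent copper, which tolerates the aldehyde. Di-ortho-substituted phenols are known substrates, the boron partner has no ortho substituent, and the para-formyl group protects the phenol from oxidation.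

Step 2
Reactants: 3 3,5-dimethoxy-4-(3,4,5-trimethoxyphenoxy)benzaldehyde
Product: 5 3,5-dimethoxy-4-(3,4,5-trimethoxyphenoxy)phenol, via aryl formate 4 (not isolated)
Conditions: mCPBA (1.3 equiv), CH2Cl2, 0 °C to rt; then K2CO3 (0.2 equiv), MeOH, rt
Reagents that add atoms: 3-chloroperbenzoic acid (mCPBA), OOC(=O)c1cccc(Cl)c1
Why: Baeyer–Villiger oxidation of an electron-rich benzaldehyde; the aryl group, with a para-aryloxy donor, migrates in the Criegee adduct to give formate 4, which mild methanolysis cleaves. The same sequence is standard for 3,4,5-trimethoxybenzaldehyde.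

Step 3
Reactants: 6 3,4-dichlorocyclobut-3-ene-1,2-dione; 5 3,5-dimethoxy-4-(3,4,5-trimethoxyphenoxy)phenol
Product: 8 3-[3,5-dimethoxy-4-(3,4,5-trimethoxyphenoxy)phenoxy]-4-methoxycyclobut-3-ene-1,2-dione, via 3-chloro-4-methoxycyclobut-3-ene-1,2-dione 7 (not isolated)
Conditions: MeOH (1.0 equiv), CH2Cl2, −20 to 0 °C, N2 sweep; then 5 (0.95 equiv), i-Pr2NEt (1.1 equiv), −40 to 0 °C; used after rapid filtration through a short silica pad
Reagents that add atoms: methanol, CO
Why: Two successive addition–eliminations on a vinylogous acid chloride. The first methoxy group makes 7 less electrophilic than 6, which favours mono-substitution, and chloride is a far better leaving group than methoxide, so the phenoxide of 5 should displace only the remaining chloride.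

Step 4
Reactants: 9 methyl vinyl ether; 8 3-[3,5-dimethoxy-4-(3,4,5-trimethoxyphenoxy)phenoxy]-4-methoxycyclobut-3-ene-1,2-dione
Product: 12 racemic 2-[3,5-dimethoxy-4-(3,4,5-trimethoxyphenoxy)phenoxy]-3,4-dimethoxy-4-(1-methoxyethenyl)cyclobut-2-en-1-one, via 1-methoxyvinyllithium 10 (not isolated), via lithium alkoxide 11 (not isolated)
Conditions: 9 (1.5 equiv), t-BuLi (1.15 equiv), THF/pentane, −78 to 0 °C, excess 9 purged; then 8, THF, −78 °C; then MeOTf (1.5 equiv), −78 to −40 °C; sat. NaHCO3; Et3N-deactivated silica
Reagents that add atoms: methyl trifluoromethanesulfonate, COS(=O)(=O)C(F)(F)F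
Why: α-Lithiation of the enol ether, 1,2-addition of the organolithium to a squarate carbonyl and in-flask O-methylation of the alkoxide with methyl triflate are all standard squarate chemistry. Attack is expected at the carbonyl next to the methoxy-bearing carbon, because that carbonyl is conjugated with the weaker aryloxy donor and has the smaller neighbour, while the other carbonyl is deactivated as a vinylogous methyl ester and shielded by the aryloxy group. The new quaternary centre is formed racemic and needs no control.

Step 5
Reactants: 12 racemic 2-[3,5-dimethoxy-4-(3,4,5-trimethoxyphenoxy)phenoxy]-3,4-dimethoxy-4-(1-methoxyethenyl)cyclobut-2-en-1-one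
Product: 15 2-[3,5-dimethoxy-4-(3,4,5-trimethoxyphenoxy)phenoxy]-3,4,5-trimethoxyphenol, via (Z)-dienylketene 13 (not isolated), via cyclohexa-2,4-dienone 14 (not isolated)
Conditions: degassed p-xylene (0.01 M), 135 °C, Ar, base-washed glassware
Reagents that add atoms: none
Why: This is a Moore rearrangement; the closest known reaction type is the thermolysis of squarate-derived 4-alkenyl-4-hydroxy- or 4-alkoxycyclobutenones to hydroquinones and polyoxygenated phenols. Heating opens the C1–C4 bond of the cyclobutenone in a conrotatory 4π electrocyclic reaction in which the 4-methoxy donor rotates outward and the 1-methoxyvinyl group inward, so that (Z)-dienylketene 13 has the vinyl group beside the ketene. Ring C then closes by a thermal disrotatory 6π electrocyclisation in which the ketene carbon bonds to the vinyl CH2, giving cyclohexa-2,4-dienone 14. Enolisation of its CH2–C=O unit gives the aromatic phenol irreversibly. No stereocentre is formed and the racemic C4 centre of 12 is erased. The selectivity needed is torquoselectivity (alkenyl inward), which the oxygen donor on C4 secures electronically; the position of the ring D ether next to the new hydroxyl is inherited from step 4 and cannot change here because no bond to oxygen is broken. High dilution in an aprotic, degassed solvent should keep the ketene from intermolecular capture, the enol ether from hydrolysis and the electron-rich phenol from oxidation.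

Step 6
Reactants: 16 2,4,6-trimethoxybenzaldehyde
Product: 18 2,4,6-trimethoxyphenol, via 2,4,6-trimethoxyphenyl formate 17 (not isolated)
Conditions: mCPBA (1.1 equiv), CH2Cl2, 0 °C; then K2CO3 (0.2 equiv), MeOH, rt, N2; stored under Ar and used promptly
Reagents that add atoms: 3-chloroperbenzoic acid (mCPBA), OOC(=O)c1cccc(Cl)c1
Why: Baeyer–Villiger oxidation of a very electron-rich benzaldehyde, whose aryl group migrates readily, followed by methanolysis of formate 17. The peracid is consumed before the oxidation-prone phenol is set free.

Step 7
Reactants: 19 1-bromo-2,3-dimethoxybenzene; 20 bis(pinacolato)diboron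
Product: 22 1-bromo-5-iodo-2,3-dimethoxybenzene, via pinacol boronate 21 (not isolated)
Conditions: [Ir(OMe)(cod)]2 (1 mol %), 4,4'-di-tert-butyl-2,2'-bipyridine (2 mol %), 20 (1.0 equiv), THF, 80 °C; then CuI (10 mol %), 1,10-phenanthroline (20 mol %), KI (1.5 equiv), MeOH/H2O, air, 80 °C
Reagents that add atoms: potassium iodide, [K+].[I-]
Why: Iridium-catalysed C–H borylation is governed by sterics, and in a 1,2,3-trisubstituted benzene only C5–H has no ortho substituent. The one-pot copper-catalysed iododeboronation of the aryl pinacol boronate is a known sequel, and the C–Br bond is inert to both stages.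

Step 8
Reactants: 18 2,4,6-trimethoxyphenol; 22 1-bromo-5-iodo-2,3-dimethoxybenzene
Product: 23 1-bromo-2,3-dimethoxy-5-(2,4,6-trimethoxyphenoxy)benzene
Conditions: 22 (1.2 equiv), CuI (10 mol %), picolinic acid (20 mol %), K3PO4 (2 equiv), degassed DMSO, 80 °C, N2
Reagents that add atoms: none
Why: Ullmann-type diaryl ether synthesis with the picolinic acid ligand system, which accepts 2,6-disubstituted phenols. The unhindered C–I bond should react well before the methoxy-flanked C–Br bond at this temperature, and the oxygen-free medium with monovalent copper spares the oxidation-prone phenol.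

Step 9
Reactants: 15 2-[3,5-dimethoxy-4-(3,4,5-trimethoxyphenoxy)phenoxy]-3,4,5-trimethoxyphenol; 23 1-bromo-2,3-dimethoxy-5-(2,4,6-trimethoxyphenoxy)benzene
Product: 24 trideca-O-methyl ether of the target
Conditions: 23 (1.3 equiv), CuI (30 mol %), picolinic acid (60 mol %), K3PO4 (2 equiv), degassed DMSO, 110 °C, Ar
Reagents that add atoms: none
Why: Ullmann-type etherification of a mono-ortho-substituted phenol with an ortho-methoxy aryl bromide; both partners are electron-rich and hindered, hence the higher catalyst loading and temperature. 15 has only one hydroxyl, so no regiochemical question arises.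

Step 10
Reactants: 24 trideca-O-methyl ether of the target
Product: 25 target compound CNP0228612.0
Conditions: BBr3 (30 equiv), CH2Cl2, −78 °C to rt, Ar; MeOH then H2O quench; reversed-phase chromatography with degassed, acidified solvents
Reagents that add atoms: none
Why: Lewis acid ether cleavage: boron binds each methoxy oxygen and bromide attacks the methyl carbon in an SN2 step. The diaryl ether bonds have no carbon open to such attack and should survive, and hydrolysis of the aryl borates gives the free polyphenol.

## Compound list

1 | syringaldehyde (4-hydroxy-3,5-dimethoxybenzaldehyde) | COc1cc(C=O)cc(OC)c1O | starting material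
2 | 3,4,5-trimethoxyphenylboronic acid | COc1cc(B(O)O)cc(OC)c1OC | starting material
3 | 3,5-dimethoxy-4-(3,4,5-trimethoxyphenoxy)benzaldehyde | COc1cc(C=O)cc(OC)c1Oc1cc(OC)c(OC)c(OC)c1 | intermediate
4 | 3,5-dimethoxy-4-(3,4,5-trimethoxyphenoxy)phenyl formate | COc1cc(OC=O)cc(OC)c1Oc1cc(OC)c(OC)c(OC)c1 | intermediate
5 | 3,5-dimethoxy-4-(3,4,5-trimethoxyphenoxy)phenol (D–E phenol) | COc1cc(O)cc(OC)c1Oc1cc(OC)c(OC)c(OC)c1 | intermediate
6 | 3,4-dichlorocyclobut-3-ene-1,2-dione | ClC1=C(Cl)C(=O)C1=O | starting material
7 | 3-chloro-4-methoxycyclobut-3-ene-1,2-dione | COC1=C(Cl)C(=O)C1=O | intermediate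
8 | 3-[3,5-dimethoxy-4-(3,4,5-trimethoxyphenoxy)phenoxy]-4-methoxycyclobut-3-ene-1,2-dione | COC1=C(Oc2cc(OC)c(Oc3cc(OC)c(OC)c(OC)c3)c(OC)c2)C(=O)C1=O | intermediate
9 | methyl vinyl ether | COC=C | starting material
10 | 1-methoxyvinyllithium | [Li]C(=C)OC | intermediate
11 | racemic lithium 3-[3,5-dimethoxy-4-(3,4,5-trimethoxyphenoxy)phenoxy]-2-methoxy-1-(1-methoxyethenyl)-4-oxocyclobut-2-en-1-olate | COC(=C)C1([O-])C(OC)=C(Oc2cc(OC)c(Oc3cc(OC)c(OC)c(OC)c3)c(OC)c2)C1=O.[Li+] | intermediate
12 | racemic 2-[3,5-dimethoxy-4-(3,4,5-trimethoxyphenoxy)phenoxy]-3,4-dimethoxy-4-(1-methoxyethenyl)cyclobut-2-en-1-one | COC(=C)C1(OC)C(OC)=C(Oc2cc(OC)c(Oc3cc(OC)c(OC)c(OC)c3)c(OC)c2)C1=O | intermediate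
13 | (3Z)-2-[3,5-dimethoxy-4-(3,4,5-trimethoxyphenoxy)phenoxy]-3,4,5-trimethoxyhexa-1,3,5-trien-1-one (dienylketene) | C=C(OC)/C(OC)=C(OC)\C(Oc1cc(OC)c(Oc2cc(OC)c(OC)c(OC)c2)c(OC)c1)=C=O | intermediate
14 | 2-[3,5-dimethoxy-4-(3,4,5-trimethoxyphenoxy)phenoxy]-3,4,5-trimethoxycyclohexa-2,4-dien-1-one | O=C1CC(OC)=C(OC)C(OC)=C1Oc1cc(OC)c(Oc2cc(OC)c(OC)c(OC)c2)c(OC)c1 | intermediate
15 | 2-[3,5-dimethoxy-4-(3,4,5-trimethoxyphenoxy)phenoxy]-3,4,5-trimethoxyphenol (C–D–E phenol) | Oc1cc(OC)c(OC)c(OC)c1Oc1cc(OC)c(Oc2cc(OC)c(OC)c(OC)c2)c(OC)c1 | intermediate
16 | 2,4,6-trimethoxybenzaldehyde | COc1cc(OC)c(C=O)c(OC)c1 | starting material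
17 | 2,4,6-trimethoxyphenyl formate | COc1cc(OC)c(OC=O)c(OC)c1 | intermediate
18 | 2,4,6-trimethoxyphenol | COc1cc(OC)c(O)c(OC)c1 | intermediate
19 | 1-bromo-2,3-dimethoxybenzene | COc1cccc(Br)c1OC | starting material
20 | bis(pinacolato)diboron | CC1(C)OB(OC1(C)C)B1OC(C)(C)C(C)(C)O1 | starting material
21 | 2-(3-bromo-4,5-dimethoxyphenyl)-4,4,5,5-tetramethyl-1,3,2-dioxaborolane | COc1cc(B2OC(C)(C)C(C)(C)O2)cc(Br)c1OC | intermediate
22 | 1-bromo-5-iodo-2,3-dimethoxybenzene | COc1cc(I)cc(Br)c1OC | intermediate
23 | 1-bromo-2,3-dimethoxy-5-(2,4,6-trimethoxyphenoxy)benzene (A–B bromide) | COc1cc(OC)c(Oc2cc(Br)c(OC)c(OC)c2)c(OC)c1 | intermediate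
24 | trideca-O-methyl ether of the target | COc1cc(OC)c(Oc2cc(OC)c(OC)c(Oc3cc(OC)c(OC)c(OC)c3Oc3cc(OC)c(Oc4cc(OC)c(OC)c(OC)c4)c(OC)c3)c2)c(OC)c1 | intermediate
25 | CNP0228612.0 | Oc1cc(O)c(Oc2cc(O)c(O)c(Oc3cc(O)c(O)c(O)c3Oc3cc(O)c(Oc4cc(O)c(O)c(O)c4)c(O)c3)c2)c(O)c1 | target

## Step count and least certain steps

Total steps: 10. Longest linear sequence: 7 (steps 1, 2, 3, 4, 5, 9, 10).

**Step 5 (key step).** The ketene may be diverted before it cyclises, by dimerisation or by capture with traces of water or alcohol, or the enol ether may hydrolyse before ring opening and send the substrate down other thermal paths. The pentaoxygenated phenol may also oxidise at 135 °C if oxygen is present. Fallback: the squarate line is left at phenol 5 and ring C is taken from an arene that already has its six carbons. Copper-promoted coupling (CuI, K2CO3, DMF, 120 °C) of 5 with purchased 2-bromo-3,4,5-trimethoxybenzaldehyde F1, whose ortho-formyl group activates the bromide, should give 2-[3,5-dimethoxy-4-(3,4,5-trimethoxyphenoxy)phenoxy]-3,4,5-trimethoxybenzaldehyde F2. Baeyer–Villiger oxidation with mCPBA to the corresponding aryl formate F3 and methanolysis with catalytic K2CO3 returns to the route at 15.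

**Step 4.** Addition may occur partly at the wrong carbonyl, which would end as the isomeric phenol with the ether and a methoxy group exchanged. The organolithium may also add to the aryloxy-bearing carbon and expel aryloxide, since aryloxide is a good leaving group on a squarate. Fallback: two equivalents of 5 and 6 with i-Pr2NEt give the symmetric 3,4-bis[3,5-dimethoxy-4-(3,4,5-trimethoxyphenoxy)phenoxy]cyclobut-3-ene-1,2-dione F4, whose carbonyls are equivalent. Addition of 10 gives the lithium alkoxide F5, and trapping with MeOTf gives the 2,3-bis(aryloxy)-4-methoxy-4-(1-methoxyethenyl)cyclobut-2-en-1-one F6. One equivalent of NaOMe in THF/MeOH at −20 °C then exchanges only the aryloxy group on C3 by addition–elimination at the vinylogous ester carbon, because C2 is not electrophilic. This returns to the route at 12 and releases one equivalent of 5 for reuse. It also avoids the unsymmetrical squarate of step 3.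

**Step 8.** The di-ortho-substituted phenoxide may couple slowly, so that arylation at the C–Br bond of the product or degradation of the electron-rich phenol begins to compete. Fallback: from 19 through the same boronate 21, the iodination is replaced by oxidative pinacol cleavage (NaIO4, NH4OAc, acetone/H2O) to give (3-bromo-4,5-dimethoxyphenyl)boronic acid F7. Chan–Lam coupling of F7 with 18 (Cu(OAc)2 2 equiv, pyridine, 4 Å MS, CH2Cl2, rt, N2, the second equivalent of divalent copper serving as oxidant) returns to the route at 23, with the bromide untouched.

**Step 9.** Copper insertion into the electron-rich, ortho-methoxy C–Br bond may be slow, leaving time for reductive loss of bromine and for base-mediated decay of phenol 15. The ortho-aryloxy group of 15 also hinders C–O bond formation. Fallback: the polarity of ring B is reversed. From 23, bromine–lithium exchange (n-BuLi, THF, −78 °C) gives the aryllithium F8, and B(OMe)3 followed by aqueous acid gives [2,3-dimethoxy-5-(2,4,6-trimethoxyphenoxy)phenyl]boronic acid F9. Room-temperature Chan–Lam coupling of F9 with 15 (Cu(OAc)2, pyridine, 4 Å MS, CH2Cl2) returns to the route at 24.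

**Step 10.** Cleavage of thirteen methyl ethers may stop short, and the free polyphenol may oxidise during aqueous work-up and chromatography, giving mixtures that cannot be separated as free phenols. Fallback: from 24, the crude product of the BBr3 reaction is not purified but acetylated (Ac2O, pyridine) to the trideca-acetate F10, which is stable to air and silica and can be separated from under-cleaved material. Deacetylation with catalytic NaOMe in degassed MeOH under argon, followed by neutralisation with an acidic ion-exchange resin, returns to the route at 25.

## Further compounds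

F1 | step 5 | 2-bromo-3,4,5-trimethoxybenzaldehyde (purchased partner) | COc1cc(C=O)c(Br)c(OC)c1OC
F2 | step 5 | 2-[3,5-dimethoxy-4-(3,4,5-trimethoxyphenoxy)phenoxy]-3,4,5-trimethoxybenzaldehyde | COc1cc(C=O)c(Oc2cc(OC)c(Oc3cc(OC)c(OC)c(OC)c3)c(OC)c2)c(OC)c1OC
F3 | step 5 | 2-[3,5-dimethoxy-4-(3,4,5-trimethoxyphenoxy)phenoxy]-3,4,5-trimethoxyphenyl formate | COc1cc(OC=O)c(Oc2cc(OC)c(Oc3cc(OC)c(OC)c(OC)c3)c(OC)c2)c(OC)c1OC
F4 | step 4 | 3,4-bis[3,5-dimethoxy-4-(3,4,5-trimethoxyphenoxy)phenoxy]cyclobut-3-ene-1,2-dione | O=C1C(=O)C(Oc2cc(OC)c(Oc3cc(OC)c(OC)c(OC)c3)c(OC)c2)=C1Oc1cc(OC)c(Oc2cc(OC)c(OC)c(OC)c2)c(OC)c1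
F5 | step 4 | racemic lithium 2,3-bis[3,5-dimethoxy-4-(3,4,5-trimethoxyphenoxy)phenoxy]-1-(1-methoxyethenyl)-4-oxocyclobut-2-en-1-olate | COC(=C)C1([O-])C(Oc2cc(OC)c(Oc3cc(OC)c(OC)c(OC)c3)c(OC)c2)=C(Oc2cc(OC)c(Oc3cc(OC)c(OC)c(OC)c3)c(OC)c2)C1=O.[Li+]
F6 | step 4 | racemic 2,3-bis[3,5-dimethoxy-4-(3,4,5-trimethoxyphenoxy)phenoxy]-4-methoxy-4-(1-methoxyethenyl)cyclobut-2-en-1-one | COC(=C)C1(OC)C(Oc2cc(OC)c(Oc3cc(OC)c(OC)c(OC)c3)c(OC)c2)=C(Oc2cc(OC)c(Oc3cc(OC)c(OC)c(OC)c3)c(OC)c2)C1=O
F7 | step 8 | (3-bromo-4,5-dimethoxyphenyl)boronic acid | COc1cc(B(O)O)cc(Br)c1OC
F8 | step 9 | [2,3-dimethoxy-5-(2,4,6-trimethoxyphenoxy)phenyl]lithium | COc1cc(OC)c(Oc2cc([Li])c(OC)c(OC)c2)c(OC)c1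
F9 | step 9 | [2,3-dimethoxy-5-(2,4,6-trimethoxyphenoxy)phenyl]boronic acid | COc1cc(OC)c(Oc2cc(B(O)O)c(OC)c(OC)c2)c(OC)c1
F10 | step 10 | trideca-O-acetate of the target | CC(=O)Oc1cc(OC(C)=O)c(Oc2cc(OC(C)=O)c(OC(C)=O)c(Oc3cc(OC(C)=O)c(OC(C)=O)c(OC(C)=O)c3Oc3cc(OC(C)=O)c(Oc4cc(OC(C)=O)c(OC(C)=O)c(OC(C)=O)c4)c(OC(C)=O)c3)c2)c(OC(C)=O)c1
A1 | alternative 1 | [CpRu]PF6 complex (divalent ruthenium, bound at ring C) of the trideca-O-methyl ether 24 | COc1cc(OC)c(Oc2cc(OC)c(OC)c(Oc3cc(OC)c(OC)c(OC)c3Oc3cc(OC)c(Oc4cc(OC)c(OC)c(OC)c4)c(OC)c3)c2)c(OC)c1.[cH-]1cccc1.[Ru+2].F[P-](F)(F)(F)(F)F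
A2 | alternative 1 | [CpRu(η6-1,2-dichloro-3,4,5-trimethoxybenzene)]PF6 | COc1cc(Cl)c(Cl)c(OC)c1OC.[cH-]1cccc1.[Ru+2].F[P-](F)(F)(F)(F)F
A3 | alternative 1 | 2,3-dimethoxy-5-(2,4,6-trimethoxyphenoxy)phenol (A–B phenol) | COc1cc(OC)c(Oc2cc(O)c(OC)c(OC)c2)c(OC)c1
A4 | alternative 2 | diethyl 5-[3-(benzyloxy)-4,5-dimethoxyphenoxy]-2,4,6-trihydroxybenzene-1,3-dicarboxylate | CCOC(=O)c1c(O)c(C(=O)OCC)c(O)c(Oc2cc(OC)c(OC)c(OCc3ccccc3)c2)c1O
A5 | alternative 2 | diethyl 2-[3-(benzyloxy)-4,5-dimethoxyphenoxy]propanedioate | CCOC(=O)C(Oc1cc(OC)c(OC)c(OCc2ccccc2)c1)C(=O)OCC
A6 | alternative 2 | diethyl 3-oxopentanedioate | CCOC(=O)CC(=O)CC(=O)OCC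
A7 | alternative 3 | deca-O-methyl ether of the target with free hydroxyls on rings B, C and E | COc1cc(OC)c(Oc2cc(OC)c(O)c(Oc3cc(OC)c(O)c(OC)c3Oc3cc(OC)c(Oc4cc(OC)c(O)c(OC)c4)c(OC)c3)c2)c(OC)c1
A8 | alternative 3 | corresponding trialdehyde (formyl in place of each free hydroxyl of A7) | COc1cc(OC)c(Oc2cc(OC)c(C=O)c(Oc3cc(OC)c(C=O)c(OC)c3Oc3cc(OC)c(Oc4cc(OC)c(C=O)c(OC)c4)c(OC)c3)c2)c(OC)c1
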